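**Retrosynthetic overview**
- Target 7 ⇐ hydrogenolysis of three benzyl ethers and exchange of Bu4N+ for H+ on the protected sulfate salt 5.
- 5 ⇐ key disconnection at the aryl C6–O(sulfate) bond: sulfate is delivered from trivalent iodine to C6 of luteolin 7,3',4'-tribenzyl ether 2, ortho to the free, chelated 5-OH.
- 2 ⇐ luteolin 1 by selective tribenzylation; the 5-OH is spared by its hydrogen bond to the C4 carbonyl.
- No ring is formed and no C–C bond is made: rings A, B and C come intact from luteolin.

Assumption: the target has no stereocentre, so no stereocontrol is needed; it is delivered as the free hydrogen sulfate drawn in the SMILES (kept cold, since aryl hydrogen sulfates hydrolyse on standing).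

**Step 1**
Reactants: 1 luteolin
Product: 2 luteolin 7,3',4'-tribenzyl ether
Conditions: BnBr (3.3 equiv), K2CO3 (3.5 equiv), DMF, 25 °C, 16 h
Reagents that add atoms: benzyl bromide, BrCc1ccccc1
Why: Williamson etherification; the acidic, unhindered 7-, 4'- and 3'-OH groups alkylate, while the 5-OH, locked in a hydrogen bond to the C4 carbonyl, stays free under K2CO3 at room temperature; no stereocentre is formed.

**Step 2**
Reactants: 2 luteolin 7,3',4'-tribenzyl ether
Product: 5 tetrabutylammonium salt of the 7,3',4'-tribenzyl ether of the target, via aryloxy(phenyl)iodanyl sulfate 3 (not isolated), via 6H-dienone sulfate 4 (not isolated)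
Conditions: PhIO (1.1 equiv), Bu4NHSO4 (1.1 equiv), 4 Å MS, CH2Cl2, −30 °C, 30 min; then 2, −30 → 0 °C
Reagents that add atoms: tetrabutylammonium hydrogen sulfate, CCCC[N+](CCCC)(CCCC)CCCC.OS(=O)(=O)[O-]
Why: Proposed new method: iodosylbenzene and Bu4NHSO4 give the Koser-type salt Bu4N[PhI(OH)OSO3]; the 5-OH replaces hydroxide on trivalent iodine (water is taken up by the sieves) to give 3, in which the only nucleophile is the iodine-bound sulfate; in non-polar CH2Cl2 this sulfate is passed within the complex (five- or seven-membered transition state) to C6, the single free ortho carbon, because the para carbon C8 is out of reach of an iodine-bound ligand; PhI is lost as monovalent iodine and dienone 4 (C6 transient, racemic) re-aromatises to 5, whose sulfate group and restored chelate slow a second oxidation; the closest known reactions are the ortho-acetoxylation of phenols by lead tetraacetate (Wessely oxidation), the ortho-oxygenation of phenols by 2-iodoxybenzoic acid, tosyloxy transfer from Koser's reagent and sulfate transfer from phenyliodosyl sulfate to alkenes, none of which has been shown to convert a phenol C–H bond into C–OSO3.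

**Step 3**
Reactants: 5 tetrabutylammonium salt of the 7,3',4'-tribenzyl ether of the target
Product: 7 target, via its tetrabutylammonium salt 6 (not isolated)
Conditions: H2 (1 atm), Pd/C (10% palladium on carbon), THF/MeOH (1:1), 25 °C; filter; then HNTf2 (1.0 equiv), H2O, 0 °C, CH2Cl2 wash, freeze-dry
Reagents that add atoms: none
Why: Catalytic hydrogenolysis of the three benzyl aryl ethers, under which aryl sulfate salts and the flavone C2=C3 bond are inert at 1 atm and room temperature; HNTf2 then supplies the proton while the lipophilic Bu4N+ NTf2− ion pair is washed into CH2Cl2, leaving 7 in water; no stereocentre is involved.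

**Compound list**
1 | luteolin, 2-(3,4-dihydroxyphenyl)-5,7-dihydroxy-4H-chromen-4-one | O=c1cc(-c2ccc(O)c(O)c2)oc2cc(O)cc(O)c12 | starting material
2 | luteolin 7,3',4'-tribenzyl ether, 7-(benzyloxy)-2-[3,4-bis(benzyloxy)phenyl]-5-hydroxy-4H-chromen-4-one | O=c1cc(-c2ccc(OCc3ccccc3)c(OCc3ccccc3)c2)oc2cc(OCc3ccccc3)cc(O)c12 | intermediate
3 | tetrabutylammonium {[7-(benzyloxy)-2-(3,4-bis(benzyloxy)phenyl)-4-oxo-4H-chromen-5-yl]oxy}(phenyl)-λ3-iodanyl sulfate | O=c1cc(-c2ccc(OCc3ccccc3)c(OCc3ccccc3)c2)oc2cc(OCc3ccccc3)cc(OI(c3ccccc3)OS(=O)(=O)[O-])c12.CCCC[N+](CCCC)(CCCC)CCCC | intermediate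
4 | tetrabutylammonium 7-(benzyloxy)-2-[3,4-bis(benzyloxy)phenyl]-4,5-dioxo-5,6-dihydro-4H-chromen-6-yl sulfate (C6 racemic, transient) | O=C1C=C(c2ccc(OCc3ccccc3)c(OCc3ccccc3)c2)OC2=C1C(=O)C(OS(=O)(=O)[O-])C(OCc1ccccc1)=C2.CCCC[N+](CCCC)(CCCC)CCCC | intermediate
5 | tetrabutylammonium 7-(benzyloxy)-2-[3,4-bis(benzyloxy)phenyl]-5-hydroxy-4-oxo-4H-chromen-6-yl sulfate | O=c1cc(-c2ccc(OCc3ccccc3)c(OCc3ccccc3)c2)oc2cc(OCc3ccccc3)c(OS(=O)(=O)[O-])c(O)c12.CCCC[N+](CCCC)(CCCC)CCCC | intermediate
6 | tetrabutylammonium 2-(3,4-dihydroxyphenyl)-5,7-dihydroxy-4-oxo-4H-chromen-6-yl sulfate | O=c1cc(-c2ccc(O)c(O)c2)oc2cc(O)c(OS(=O)(=O)[O-])c(O)c12.CCCC[N+](CCCC)(CCCC)CCCC | intermediate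
7 | 2-(3,4-dihydroxyphenyl)-5,7-dihydroxy-4-oxo-4H-chromen-6-yl hydrogen sulfate | O=c1cc(-c2ccc(O)c(O)c2)oc2cc(O)c(OS(=O)(=O)O)c(O)c12 | target

**Step count and risks**
Total step count: 3. Longest linear sequence: 3.

The three steps most likely to fail:

Step 2, the proposed new step. The sulfate may go to C8 (para) or C3, the product may be oxidised further, or ligand exchange at the chelated 5-OH may be too slow. The fallback uses known chemistry, sets out from 2 and comes back to the route at 5. Iodination ortho to the free 5-OH with benzyltrimethylammonium dichloroiodate and CaCO3 in CH2Cl2/MeOH at room temperature gives 6-iodoluteolin 7,3',4'-tribenzyl ether F1. Ullmann-type hydroxylation (CuI, 8-hydroxyquinoline, KOH, DMSO/H2O, 100 °C, argon, work-up with aqueous AcOH) gives 6-hydroxyluteolin 7,3',4'-tribenzyl ether F2. Sulfation of its only unchelated hydroxyl with Bu4NHSO4 and DCC in pyridine at room temperature gives 5.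

Step 3. Hydrogenation may also reduce the C2=C3 bond, or the sulfate may be lost. The fallback sets out from 5 and comes back to the route at 6. The benzyl ethers are removed by SN2 attack of NaSEt in DMF at 100 °C under argon, not by hydrogen; neutralisation with AcOH and extraction of the tetrabutylammonium ion pair gives 6. No new compound is made on this way (F0). The proton exchange of step 3 then gives 7.

Step 1. Partial benzylation of the 5-OH, or incomplete benzylation, may give a mixture. The fallback sets out from 1 and comes back to the route at 2. Exhaustive benzylation (BnBr in excess, K2CO3, DMF, 80 °C) gives luteolin 5,7,3',4'-tetrabenzyl ether F3. Chelation-controlled removal of the 5-O-benzyl group alone with MgBr2·OEt2 in toluene/Et2O at 60 °C gives 2.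

**Further compounds**
F1 | step 2 | 6-iodoluteolin 7,3',4'-tribenzyl ether, 7-(benzyloxy)-2-[3,4-bis(benzyloxy)phenyl]-5-hydroxy-6-iodo-4H-chromen-4-one | O=c1cc(-c2ccc(OCc3ccccc3)c(OCc3ccccc3)c2)oc2cc(OCc3ccccc3)c(I)c(O)c12
F2 | step 2 | 6-hydroxyluteolin 7,3',4'-tribenzyl ether, 7-(benzyloxy)-2-[3,4-bis(benzyloxy)phenyl]-5,6-dihydroxy-4H-chromen-4-one | O=c1cc(-c2ccc(OCc3ccccc3)c(OCc3ccccc3)c2)oc2cc(OCc3ccccc3)c(O)c(O)c12
F0 | step 3 | none | none
F3 | step 1 | luteolin 5,7,3',4'-tetrabenzyl ether, 5,7-bis(benzyloxy)-2-[3,4-bis(benzyloxy)phenyl]-4H-chromen-4-one | O=c1cc(-c2ccc(OCc3ccccc3)c(OCc3ccccc3)c2)oc2cc(OCc3ccccc3)cc(OCc3ccccc3)c12
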